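**Retrosynthetic overview**

- Target 20 comes from enone diol 18 by acylation of O8 (methacrylate) and then of the tertiary O11 (acetate). 18 comes from hydroxy ester 15 by MeMgBr (builds C11), hydrolysis of the ring A dienol ether and equilibration of C1.
- Key disconnection of ring B (C1, C5, C6, C7, C8, C9, C10) at C6–C7 and C9–C10. The feature used: C7 carries the ester-level carbon C11 beside oxygenated C8, so C7–C8–C9 is the siloxyvinyl diazoacetate 11, and C6=C5–C1=C10 is an s-cis diene exocyclic to ring A (triene 8).
- Rhodium carbenoid cyclopropanation of C5=C6 and Cope rearrangement of the divinylcyclopropane give 13 and set C10. C7 and C8 follow from a chelation-controlled reduction, C1 from thermodynamic control.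
- Ring order: ring A is bought with dione 1; the three-membered ring C5–C6–C7 is transient; ring B closes in step 7. Triene 8 comes from 1, isobutanol and acetaldehyde; 11 comes from methyl acetoacetate.

Key step: step 7

Assumption: Rh2(R-PTAD)4 is taken to attack the C5=C6 face that gives (5R,7S)-12 and hence (10S)-13, the sense this ligand family shows with terminal alkenes; only the hand of the catalyst would change if the opposite sense were found.

Guaiane numbering is used for atoms throughout (C1 ring-fusion CH, C3 ketone, C4/C5 alkene, C7 bears C11, C8 bears O, C10 bears C14).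

**Route**

Step 1
Reactants: 1 2-methylcyclopentane-1,3-dione; 2 2-methylpropan-1-ol
Product: 3 3-isobutoxy-2-methylcyclopent-2-en-1-one
Conditions: p-TsOH·H2O (cat.), toluene, reflux, Dean–Stark trap
Reagents that add atoms: none
Why: Acid-catalysed O-alkylation of the enolised cyclic 1,3-diketone with azeotropic removal of water (vinylogous ester formation) gives a single product because the dione is symmetric.

Step 2
Reactants: 3 3-isobutoxy-2-methylcyclopent-2-en-1-one; 4 acetaldehyde
Product: 5 5-(1-hydroxyethyl)-3-isobutoxy-2-methylcyclopent-2-en-1-one (diastereomer mixture)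
Conditions: LiN(iPr)2 (LDA), THF, −78 °C; then 4, −78 °C; aq NH4Cl
Reagents that add atoms: none
Why: Kinetic deprotonation of the vinylogous ester by LDA takes place at the alpha-prime carbon (the later C1) and the lithium enolate adds to the aldehyde in a directed aldol addition, the mixture of carbinol diastereomers being irrelevant since both centres become sp2 in step 3.

Step 3
Reactants: 5 5-(1-hydroxyethyl)-3-isobutoxy-2-methylcyclopent-2-en-1-one
Product: 7 (5E)-5-ethylidene-3-isobutoxy-2-methylcyclopent-2-en-1-one, via mesylate 6 (not isolated)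
Conditions: MsCl, Et3N, CH2Cl2, 0 °C; then DBU, 0 to 23 °C
Reagents that add atoms: methanesulfonyl chloride, CS(=O)(=O)Cl (its atoms stay only in 6)
Why: Mesylation followed by E1cB elimination through the ketone enolate gives the exocyclic enone with the thermodynamically preferred E geometry (methyl anti to the carbonyl), and a shift of the double bond into the ring is excluded because it would produce a cyclopentadienone.

Step 4
Reactants: 7 (5E)-5-ethylidene-3-isobutoxy-2-methylcyclopent-2-en-1-one
Product: 8 (5E)-5-ethylidene-3-isobutoxy-2-methyl-1-methylidenecyclopent-2-ene (ring A triene)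
Conditions: Cp2TiMe2 (2.5 equiv), toluene–THF, 65 °C, dark; pentane, filtration through basic alumina
Reagents that add atoms: dimethyltitanocene Cp2TiMe2, C[Ti](C)(C1C=CC=C1)C1C=CC=C1
Why: Petasis olefination, in which the titanium methylidene formed by loss of methane converts the ester-like, cross-conjugated carbonyl into the exocyclic methylene through an oxatitanacyclobutane under neutral conditions that spare the enol ether and the E ethylidene group.

Step 5
Reactants: 9 methyl acetoacetate
Product: 10 methyl 2-diazo-3-oxobutanoate
Conditions: 4-acetamidobenzenesulfonyl azide, Et3N, MeCN, 0 to 23 °C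
Reagents that add atoms: 4-acetamidobenzenesulfonyl azide, CC(=O)Nc1ccc(cc1)S(=O)(=O)N=[N+]=[N-]
Why: Regitz diazo transfer from the sulfonyl azide to the ammonium enolate of the 1,3-dicarbonyl compound is the standard route to 2-diazo-3-oxo esters.

Step 6
Reactants: 10 methyl 2-diazo-3-oxobutanoate
Product: 11 methyl 3-(tert-butyldimethylsilyloxy)-2-diazobut-3-enoate
Conditions: TBSOTf, Et3N, CH2Cl2, 0 °C
Reagents that add atoms: tert-butyldimethylsilyl trifluoromethanesulfonate, CC(C)(C)[Si](C)(C)OS(=O)(=O)C(F)(F)F
Why: Soft enolisation (silyl triflate activation of the acetyl carbonyl and deprotonation of its methyl group by the amine) gives the silyl enol ether, and only the terminal enol ether can form because the diazo carbon bears no hydrogen.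

Step 7
Reactants: 8 (5E)-5-ethylidene-3-isobutoxy-2-methyl-1-methylidenecyclopent-2-ene; 11 methyl 3-(tert-butyldimethylsilyloxy)-2-diazobut-3-enoate
Product: 13 methyl (8S)-6-(tert-butyldimethylsilyloxy)-2-isobutoxy-3,8-dimethyl-1,4,7,8-tetrahydroazulene-5-carboxylate, via spiro divinylcyclopropane 12 (not isolated)
Conditions: Rh2(R-PTAD)4 (1 mol %), hexanes, −26 °C, 11 (1.3 equiv) added over 2 h; then 23 °C; chromatography on Et3N-deactivated silica
Reagents that add atoms: none
Why: Rh2(R-PTAD)4 expels N2 from 11 to give a divalent rhodium donor/acceptor carbenoid, electrophilic at C7, which is attacked by the terminal methylene C6 of the alkoxydiene C6=C5–C4=C3–O and closes cyclopropane 12 (C6–C7 and C5–C7), and this cis-divinylcyclopropane then undergoes a boat Cope rearrangement at or below room temperature, forming C9–C10 and breaking C5–C7. This is the tandem cyclopropanation/Cope rearrangement of vinyl diazoacetates with 1,3-dienes (formal (4+3) cycloaddition), established for 2-siloxyvinyl diazoacetates, alkoxydienes and chiral dirhodium tetracarboxylates. The three-membered ring closes by concerted asynchronous (2+1) carbene transfer and ring B by the (3,3) sigmatropic shift, that is, enlargement of the cyclopropane by the four diene carbons, with the diene C6=C5–C1=C10 held s-cis by ring A. C10 is the only stereocentre that remains: the ligand sphere decides which face of C5=C6 is attacked (5R,7S in 12), and the boat transition state, in which the E methyl C14 points away from the cyclopropane, relays this to 10S. The step needs (a) site selectivity, secured because C3=C4 is tetrasubstituted and C1=C10 trisubstituted, both poor partners for donor/acceptor carbenoids, whereas C6 is unsubstituted and is the nucleophilic terminus of the dienol ether, (b) the siloxyvinyl group cis to the ethylidene arm across the spiro carbon C5, expected because that flank offers only the flat C10–H edge while the other carries the C4 methyl, so that the slim ester should turn to the methyl side, and (c) enantiofacial control by the catalyst. A spiro isomer with the two groups exchanged cannot rearrange, because C3=C4 is endocyclic and locked s-trans to the cyclopropane, and would be removed by chromatography.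

Step 8
Reactants: 13 methyl (8S)-6-(tert-butyldimethylsilyloxy)-2-isobutoxy-3,8-dimethyl-1,4,7,8-tetrahydroazulene-5-carboxylate
Product: 14 methyl (8S)-2-isobutoxy-3,8-dimethyl-6-oxo-1,4,5,6,7,8-hexahydroazulene-5-carboxylate (C7 epimers and enol)
Conditions: Bu4NF (TBAF), THF, −78 to 0 °C; aq NH4Cl
Reagents that add atoms: none
Why: Fluoride-induced cleavage of the silyl enol ether (desilylation) releases the stabilised enolate, which is protonated on work-up to the beta-keto ester as an equilibrating mixture of C7 epimers and enol, while the base-stable isobutyl dienol ether of ring A and C10 are untouched.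

Step 9
Reactants: 14 methyl (8S)-2-isobutoxy-3,8-dimethyl-6-oxo-1,4,5,6,7,8-hexahydroazulene-5-carboxylate
Product: 15 methyl (5S,6R,8S)-6-hydroxy-2-isobutoxy-3,8-dimethyl-1,4,5,6,7,8-hexahydroazulene-5-carboxylate (guaiane 7S,8R,10S; ester, OH and methyl all cis)
Conditions: Zn(BH4)2, Et2O, −20 to 0 °C; aq NH4Cl
Reagents that add atoms: none
Why: Chelation-controlled hydride reduction of the beta-keto ester, in which the hydride should reach C8 of the zinc chelate from the face anti to the ring bond C7–C6 (giving the cis hydroxy ester) and anti to the C10 methyl (held pseudoaxial over the other face by A(1,2) strain against C2 of the diene), while epimerisation of C7 through the enol feeds the matching epimer (dynamic kinetic resolution), so that the ester, O8 and C14 end on one face (7S,8R).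

Step 10
Reactants: 15 methyl (5S,6R,8S)-6-hydroxy-2-isobutoxy-3,8-dimethyl-1,4,5,6,7,8-hexahydroazulene-5-carboxylate
Product: 16 (5S,6R,8S)-5-(2-hydroxypropan-2-yl)-2-isobutoxy-3,8-dimethyl-1,4,5,6,7,8-hexahydroazulen-6-ol
Conditions: MeMgBr (5 equiv), THF, 0 to 23 °C; aq NH4Cl
Reagents that add atoms: methylmagnesium bromide, C[Mg]Br
Why: Double Grignard addition to the methyl ester, in which two equivalents add through the transient methyl ketone after deprotonation of the C8 hydroxyl to build the tertiary carbinol C11, addition at 0 °C being faster than enolisation at C7, so that no stereocentre is touched.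

Step 11
Reactants: 16 (5S,6R,8S)-5-(2-hydroxypropan-2-yl)-2-isobutoxy-3,8-dimethyl-1,4,5,6,7,8-hexahydroazulen-6-ol
Product: 18 (1R,7S,8R,10S)-8,11-dihydroxyguai-4-en-3-one, via C1-epimeric enone diol 17 (not isolated)
Conditions: 1 M aq HCl, THF, 0 to 23 °C; NaHCO3 work-up; then DBU (0.3 equiv), CH2Cl2, 23 °C
Reagents that add atoms: water, O
Why: Enol ether hydrolysis followed by base equilibration, in which protonation of the alkoxydiene at C1 and addition of water to the oxocarbenium ion at C3 can give only the conjugated 4-en-3-one, and DBU then equilibrates the gamma-centre C1 through the extended dienolate to the more stable epimer in which C2 and the C10 methyl are trans-diequatorial on ring B (1R).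

Step 12
Reactants: 18 (1R,7S,8R,10S)-8,11-dihydroxyguai-4-en-3-one
Product: 19 (1R,7S,8R,10S)-11-hydroxy-3-oxoguai-4-en-8-yl 2-methylprop-2-enoate
Conditions: methacryloyl chloride, Et3N, DMAP (cat.), BHT (trace), CH2Cl2, −20 to 0 °C
Reagents that add atoms: methacryloyl chloride, C=C(C)C(=O)Cl
Why: DMAP-catalysed acylation with the acid chloride (esterification) takes the secondary C8 hydroxyl and leaves the far more hindered tertiary C11 hydroxyl, while low temperature and a radical inhibitor keep the methacrylate from polymerising and no stereocentre is affected.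

Step 13
Reactants: 19 (1R,7S,8R,10S)-11-hydroxy-3-oxoguai-4-en-8-yl 2-methylprop-2-enoate
Product: 20 (1R,7S,8R,10S)-11-acetoxy-3-oxoguai-4-en-8-yl 2-methylprop-2-enoate (target)
Conditions: Ac2O, DMAP, Et3N, BHT (trace), CH2Cl2, 23 to 40 °C
Reagents that add atoms: acetic anhydride, CC(=O)OC(C)=O
Why: DMAP-catalysed acetylation (nucleophilic acyl-transfer catalysis), in which the N-acetylpyridinium ion is reactive enough to esterify the tertiary C11 alcohol under basic conditions that should cause neither ionisation at C11 nor migration of the C8 ester, C1 being already at its equilibrium configuration.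

**Compound list**

1 | 2-methylcyclopentane-1,3-dione | CC1C(=O)CCC1=O | starting material
2 | 2-methylpropan-1-ol (isobutanol) | CC(C)CO | starting material
3 | 3-isobutoxy-2-methylcyclopent-2-en-1-one | CC1=C(OCC(C)C)CCC1=O | intermediate
4 | acetaldehyde | CC=O | starting material
5 | 5-(1-hydroxyethyl)-3-isobutoxy-2-methylcyclopent-2-en-1-one (diastereomer mixture) | CC(O)C1CC(OCC(C)C)=C(C)C1=O | intermediate
6 | 1-(4-isobutoxy-3-methyl-2-oxocyclopent-3-en-1-yl)ethyl methanesulfonate | CC(OS(C)(=O)=O)C1CC(OCC(C)C)=C(C)C1=O | intermediate (not isolated)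
7 | (5E)-5-ethylidene-3-isobutoxy-2-methylcyclopent-2-en-1-one | C/C=C1\CC(OCC(C)C)=C(C)C1=O | intermediate
8 | (5E)-5-ethylidene-3-isobutoxy-2-methyl-1-methylidenecyclopent-2-ene | C=C1C(C)=C(OCC(C)C)C/C1=C\C | intermediate
9 | methyl acetoacetate | COC(=O)CC(C)=O | starting material
10 | methyl 2-diazo-3-oxobutanoate | COC(=O)C(=[N+]=[N-])C(C)=O | intermediate
11 | methyl 3-(tert-butyldimethylsilyloxy)-2-diazobut-3-enoate | COC(=O)C(=[N+]=[N-])C(=C)O[Si](C)(C)C(C)(C)C | intermediate
12 | methyl (1S,3R,7E)-1-[1-(tert-butyldimethylsilyloxy)ethenyl]-7-ethylidene-5-isobutoxy-4-methylspiro[2.4]hept-4-ene-1-carboxylate (guaiane 5R,7S; siloxyvinyl cis to the ethylidene-bearing carbon) | COC(=O)[C@@]1(C(=C)O[Si](C)(C)C(C)(C)C)C[C@@]12C(C)=C(OCC(C)C)C/C2=C\C | intermediate (not isolated)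
13 | methyl (8S)-6-(tert-butyldimethylsilyloxy)-2-isobutoxy-3,8-dimethyl-1,4,7,8-tetrahydroazulene-5-carboxylate (guaiane 10S) | COC(=O)C1=C(O[Si](C)(C)C(C)(C)C)C[C@H](C)C2=C(C1)C(C)=C(OCC(C)C)C2 | intermediate
14 | methyl (8S)-2-isobutoxy-3,8-dimethyl-6-oxo-1,4,5,6,7,8-hexahydroazulene-5-carboxylate (C7 epimers and enol) | O=C1C[C@H](C)C2=C(CC1C(=O)OC)C(C)=C(OCC(C)C)C2 | intermediate
15 | methyl (5S,6R,8S)-6-hydroxy-2-isobutoxy-3,8-dimethyl-1,4,5,6,7,8-hexahydroazulene-5-carboxylate | O[C@@H]1C[C@H](C)C2=C(C[C@@H]1C(=O)OC)C(C)=C(OCC(C)C)C2 | intermediate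
16 | (5S,6R,8S)-5-(2-hydroxypropan-2-yl)-2-isobutoxy-3,8-dimethyl-1,4,5,6,7,8-hexahydroazulen-6-ol | O[C@@H]1C[C@H](C)C2=C(C[C@@H]1C(C)(C)O)C(C)=C(OCC(C)C)C2 | intermediate
17 | (7S,8R,10S)-8,11-dihydroxyguai-4-en-3-one, C1 epimers as formed | O[C@@H]1C[C@H](C)C2CC(=O)C(C)=C2C[C@@H]1C(C)(C)O | intermediate (not isolated)
18 | (1R,7S,8R,10S)-8,11-dihydroxyguai-4-en-3-one | O[C@@H]1C[C@H](C)[C@H]2CC(=O)C(C)=C2C[C@@H]1C(C)(C)O | intermediate
19 | (1R,7S,8R,10S)-11-hydroxy-3-oxoguai-4-en-8-yl 2-methylprop-2-enoate | C=C(C)C(=O)O[C@@H]1C[C@H](C)[C@H]2CC(=O)C(C)=C2C[C@@H]1C(C)(C)O | intermediate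
20 | (1R,7S,8R,10S)-11-acetoxy-3-oxoguai-4-en-8-yl 2-methylprop-2-enoate | C=C(C)C(=O)O[C@@H]1C[C@H](C)[C@H]2CC(=O)C(C)=C2C[C@@H]1C(C)(C)OC(C)=O | target

**Totals**

Total step count: 13. Longest linear sequence: 11 steps (steps 1 to 4 and 7 to 13).

**Steps most likely to fail**

1. Step 7. The carbenoid may close the cyclopropane with the siloxyvinyl group on the methyl-bearing C4 side of the spiro carbon instead of the ethylidene side. That spiro isomer has no path to the (3,3) shift, and if it is forced open by heat both ends can rotate, which would lower the enantiomeric purity. Weak facial discrimination at this 1,1-disubstituted alkene would have the same effect.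
 Fallback (changes the substrate design): the C4 methyl is left out of the diene, so that the ethylidene arm is the only carbon-substituted flank of the methylene group and, as with 2-substituted butadienes in this reaction class, should lie cis to the carbenoid vinyl group. C15 is then added to the finished enone. The fallback sets out from 2 (with purchased cyclopentane-1,3-dione F1) and returns at 18.
 - Cyclopentane-1,3-dione F1 and 2 (p-TsOH, toluene, reflux) give 3-isobutoxycyclopent-2-en-1-one F2.
 - LDA and 4 give 5-(1-hydroxyethyl)-3-isobutoxycyclopent-2-en-1-one F3; MsCl/Et3N gives 1-(4-isobutoxy-2-oxocyclopent-3-en-1-yl)ethyl methanesulfonate F4, and DBU gives (5E)-5-ethylidene-3-isobutoxycyclopent-2-en-1-one F5.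
 - Cp2TiMe2 gives (5E)-5-ethylidene-3-isobutoxy-1-methylidenecyclopent-2-ene F6.
 - With 11 and Rh2(R-PTAD)4 as in step 7, the demethyl spiro divinylcyclopropane F7 should rearrange to the demethyl cycloadduct F8.
 - TBAF gives the demethyl keto ester F9, Zn(BH4)2 the demethyl hydroxy ester F10, MeMgBr the demethyl diol F11, and aqueous HCl in THF the 15-nor enone diol F12 (C1 as formed).
 - I2 and pyridine in CH2Cl2 iodinate the enone alpha-carbon C4 to give the 4-iodo enone diol F13.
 - Suzuki coupling with MeB(OH)2 (Pd(dppf)Cl2, K2CO3, dioxane–water, 80 °C) installs C15 while the carbonate equilibrates C1, giving 18.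

2. Step 9. Hydride may be delivered to the C8 face that carries the C10 methyl, or without chelation, so that 1,3-induction is incomplete and several C7/C8 diastereomers form.
 Fallback (catalyst control in place of substrate control): it sets out from 14 and returns at 15 with no new compound. A ketoreductase chosen from a screening panel for the cis (8R) alcohol is used with NADP+ and isopropanol recycling in phosphate buffer at pH 7 with DMSO as cosolvent at 30 °C. The enzyme fixes C8 absolutely and reduces only the matching C7 epimer while C7 racemises through the enol (dynamic kinetic reduction), so the remote C10 methyl no longer decides the outcome.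

3. Step 4. The deactivated cross-conjugated carbonyl may react so slowly at 65 °C that the titanium reagent decomposes first, or the electron-rich triene may dimerise or isomerise during the prolonged heating.
 Fallback (addition and elimination at low temperature in place of a hot carbonyl methylenation): it sets out from 7 and returns at 8. Me3SiCH2Li with anhydrous CeCl3 in THF at −78 °C adds 1,2 to the carbonyl and gives (5E)-5-ethylidene-3-isobutoxy-2-methyl-1-[(trimethylsilyl)methyl]cyclopent-2-en-1-ol F14, which is used crude. KH in THF at 0 °C then brings about syn elimination of trimethylsilanolate (Peterson olefination) to give 8.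

**Further compounds**

F1 | step 7 | cyclopentane-1,3-dione | O=C1CCC(=O)C1
F2 | step 7 | 3-isobutoxycyclopent-2-en-1-one | CC(C)COC1=CC(=O)CC1
F3 | step 7 | 5-(1-hydroxyethyl)-3-isobutoxycyclopent-2-en-1-one | CC(O)C1CC(OCC(C)C)=CC1=O
F4 | step 7 | 1-(4-isobutoxy-2-oxocyclopent-3-en-1-yl)ethyl methanesulfonate | CC(OS(C)(=O)=O)C1CC(OCC(C)C)=CC1=O
F5 | step 7 | (5E)-5-ethylidene-3-isobutoxycyclopent-2-en-1-one | C/C=C1\CC(OCC(C)C)=CC1=O
F6 | step 7 | (5E)-5-ethylidene-3-isobutoxy-1-methylidenecyclopent-2-ene | C=C1C=C(OCC(C)C)C/C1=C\C
F7 | step 7 | demethyl spiro divinylcyclopropane: methyl (7E)-1-[1-(tert-butyldimethylsilyloxy)ethenyl]-7-ethylidene-5-isobutoxyspiro[2.4]hept-4-ene-1-carboxylate, same spatial arrangement as 12 | COC(=O)[C@@]1(C(=C)O[Si](C)(C)C(C)(C)C)C[C@@]12C=C(OCC(C)C)C/C2=C\C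
F8 | step 7 | demethyl cycloadduct: methyl (8S)-6-(tert-butyldimethylsilyloxy)-2-isobutoxy-8-methyl-1,4,7,8-tetrahydroazulene-5-carboxylate | COC(=O)C1=C(O[Si](C)(C)C(C)(C)C)C[C@H](C)C2=C(C1)C=C(OCC(C)C)C2
F9 | step 7 | demethyl keto ester: methyl (8S)-2-isobutoxy-8-methyl-6-oxo-1,4,5,6,7,8-hexahydroazulene-5-carboxylate | O=C1C[C@H](C)C2=C(CC1C(=O)OC)C=C(OCC(C)C)C2
F10 | step 7 | demethyl hydroxy ester: methyl (5S,6R,8S)-6-hydroxy-2-isobutoxy-8-methyl-1,4,5,6,7,8-hexahydroazulene-5-carboxylate | O[C@@H]1C[C@H](C)C2=C(C[C@@H]1C(=O)OC)C=C(OCC(C)C)C2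
F11 | step 7 | demethyl diol: (5S,6R,8S)-5-(2-hydroxypropan-2-yl)-2-isobutoxy-8-methyl-1,4,5,6,7,8-hexahydroazulen-6-ol | O[C@@H]1C[C@H](C)C2=C(C[C@@H]1C(C)(C)O)C=C(OCC(C)C)C2
F12 | step 7 | 15-nor enone diol: (5S,6R,8S)-6-hydroxy-5-(2-hydroxypropan-2-yl)-8-methyl-4,5,6,7,8,8a-hexahydroazulen-2(1H)-one, C8a epimers | O[C@@H]1C[C@H](C)C2CC(=O)C=C2C[C@@H]1C(C)(C)O
F13 | step 7 | 4-iodo enone diol: (5S,6R,8S)-6-hydroxy-5-(2-hydroxypropan-2-yl)-3-iodo-8-methyl-4,5,6,7,8,8a-hexahydroazulen-2(1H)-one, C8a epimers | O[C@@H]1C[C@H](C)C2CC(=O)C(I)=C2C[C@@H]1C(C)(C)O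
F0 | step 9 | none | none
F14 | step 4 | (5E)-5-ethylidene-3-isobutoxy-2-methyl-1-[(trimethylsilyl)methyl]cyclopent-2-en-1-ol | C[Si](C)(C)CC1(O)C(C)=C(OCC(C)C)C/C1=C\C
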